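Ring A is disconnected at C4a–C8a and C5–C6. Its pattern, oxygens on C7 and C8a in a meta relation and the two carbon substituents on the adjacent atoms C4a (the C4 acyl group) and C5 (isopentyl), is the imprint of a 1,3-dioxygenated diene adding across a β-alkyl ynone. One thermal operation therefore unites the bis(silyl enol ether) of dimedone with the C4a≡C5 triple bond, expels isobutene and leaves the complete carbon skeleton as a resorcinol ketone. The precursor is an isopentyl ynone whose acyl chain carries C3, C2 as a hydrogenolysable cyclic ketal and the benzyl-protected hydroxypyrone; neutral hydrogenolysis and a crystallisation-driven resolution finish the synthesis.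

Key step: step 7

Assumption: C2 (R by CIP: O1 > OH > C3 > CH2-pyrone) is the only stereocentre and epimerises in solution by ring–chain tautomerism, so it is fixed last; the amine enantiomer that gives the less soluble salt with the (2R)-hemiketal is assigned by a test crystallisation.

Precursor design: C2 is carried as the cyclic o-xylylene ketal (a 1,5-dihydro-2,4-benzodioxepine) and not as an open-chain bis(benzyl) ketal, because a β,β-dialkoxy ketone with two independent alkoxy groups can lose one irreversibly on heating, whereas the tethered ketal reopens only reversibly, forms under mild silyl-triflate catalysis and is still cleaved by neutral hydrogenolysis.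

Step 1
Reactants: 1 4-hydroxy-6-methyl-2H-pyran-2-one
Product: 2 4-(benzyloxy)-6-methyl-2H-pyran-2-one
Conditions: BnBr, K2CO3, DMF, 50 °C
Reagents that add atoms: benzyl bromide, BrCc1ccccc1
Why: Williamson-type O-alkylation of the acidic vinylogous carboxylic acid (pKa about 5), which under carbonate conditions in a dipolar solvent should go to O4 of the 2-pyrone as in the routine 4-O-methylation of this lactone.

Step 2
Reactants: 2 4-(benzyloxy)-6-methyl-2H-pyran-2-one
Product: 4 [4-(benzyloxy)-2-oxo-2H-pyran-6-yl]acetic acid, via lithiated pyrone 3 (not isolated)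
Conditions: LiN(iPr)2 (LDA), THF, −78 °C; CO2; then 1 M HCl, 0 °C
Reagents that add atoms: carbon dioxide, O=C=O
Why: Lateral deprotonation of the C6 methyl group gives the extended lithium dienolate 3 (the established metalation site of 4-alkoxy-6-methyl-2-pyrones), which should be carboxylated at the exocyclic carbon by CO2 (carboxylation of a vinylogous ester enolate).

Step 3
Reactants: 4 [4-(benzyloxy)-2-oxo-2H-pyran-6-yl]acetic acid; 5 Meldrum's acid (2,2-dimethyl-1,3-dioxane-4,6-dione)
Product: 8 4-[4-(benzyloxy)-2-oxo-2H-pyran-6-yl]-N-methoxy-N-methyl-3-oxobutanamide, via acyl Meldrum's acid 6 (not isolated), via acylketene 7 (not isolated)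
Conditions: DCC, DMAP, CH2Cl2, 0 °C to rt; then MeNHOMe·HCl, pyridine, toluene, 80 °C
Reagents that add atoms: N,O-dimethylhydroxylamine hydrochloride, CNOC.Cl
Why: Carbodiimide-mediated C-acylation of Meldrum's acid, then thermal loss of acetone and CO2 from 6 to the acylketene 7 and its capture by the hydroxylamine (aminolysis of an acyl Meldrum's acid), should give the β-keto Weinreb amide under near-neutral conditions that never expose the pyrone to alkoxide or hydroxide.

Step 4
Reactants: 8 4-[4-(benzyloxy)-2-oxo-2H-pyran-6-yl]-N-methoxy-N-methyl-3-oxobutanamide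
Product: 9 2-(3-{[4-(benzyloxy)-2-oxo-2H-pyran-6-yl]methyl}-1,5-dihydro-3H-2,4-benzodioxepin-3-yl)-N-methoxy-N-methylacetamide
Conditions: 1,2-C6H4(CH2OH)2, iPrOSiMe3, Me3SiOTf (cat.), CH2Cl2, −20 °C to rt
Reagents that add atoms: 1,2-benzenedimethanol, OCc1ccccc1CO
Why: Noyori-type ketalisation, in which the silyl triflate activates the ketone and the diol, silylated in the flask, adds twice with irreversible formation of hexamethyldisiloxane, the rigid o-xylylene backbone favouring closure of the seven-membered ketal; no stereocentre arises because the diol is symmetric.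

Step 5
Reactants: 9 2-(3-{[4-(benzyloxy)-2-oxo-2H-pyran-6-yl]methyl}-1,5-dihydro-3H-2,4-benzodioxepin-3-yl)-N-methoxy-N-methylacetamide; 10 5-methylhex-1-yne
Product: 13 1-(3-{[4-(benzyloxy)-2-oxo-2H-pyran-6-yl]methyl}-1,5-dihydro-3H-2,4-benzodioxepin-3-yl)-7-methyloct-3-yn-2-one, via lithium acetylide 11 (not isolated), via tetrahedral adduct 12 (not isolated)
Conditions: 10, n-BuLi, THF, −78 °C; then 9, −78 to −30 °C; AcOH quench at −78 °C
Reagents that add atoms: none
Why: Weinreb ketone synthesis, in which the lithium acetylide 11 adds once to the amide and the chelated adduct 12 releases the ynone only on quench, the donor-substituted pyrone carbonyl being far less electrophilic than the amide at −78 °C.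

Step 6
Reactants: 14 dimedone (5,5-dimethylcyclohexane-1,3-dione)
Product: 16 5,5-dimethyl-1,3-bis(trimethylsilyloxy)cyclohexa-1,3-diene, via mono(silyl enol ether) 15 (not isolated)
Conditions: Me3SiOTf, Et3N, Et2O, 0 °C to rt
Reagents that add atoms: trimethylsilyl trifluoromethanesulfonate, C[Si](C)(C)OS(=O)(=O)C(F)(F)F
Why: Double soft enolisation and O-silylation of the 1,3-dione with silyl triflate and amine (silyl enol ether formation), the second, vinylogous enolisation of 15 giving the conjugated diene, which is the same compound whichever side enolises because dimedone is symmetric.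

Step 7
Reactants: 13 1-(3-{[4-(benzyloxy)-2-oxo-2H-pyran-6-yl]methyl}-1,5-dihydro-3H-2,4-benzodioxepin-3-yl)-7-methyloct-3-yn-2-one; 16 5,5-dimethyl-1,3-bis(trimethylsilyloxy)cyclohexa-1,3-diene
Product: 19 1-[2,4-dihydroxy-6-(3-methylbutyl)phenyl]-2-(3-{[4-(benzyloxy)-2-oxo-2H-pyran-6-yl]methyl}-1,5-dihydro-3H-2,4-benzodioxepin-3-yl)ethan-1-one, via bicyclo[2.2.2]octadiene cycloadduct 17 (not isolated), via bis(trimethylsilyl) aryl ether 18 (not isolated)
Conditions: 16 (4 equiv), o-xylene, 80 °C then 140 °C (isobutene vented); then Bu4NF, AcOH, THF, 0 °C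
Reagents that add atoms: none
Why: A thermal normal-demand [4+2] addition of the electron-rich diene 16 across the ynone triple bond should give the bicyclo[2.2.2]octadiene 17, which on further heating undergoes a retro-[4+2] loss of isobutene driven by aromatisation. The closest known reaction type is the Alder–Rickert benzannulation of dimedone-derived bis(silyloxy)dienes with acetylenic carbonyl compounds, which gives resorcinols. Ring A is closed by an intermolecular concerted cycloaddition that forms C5–C6 and C4a–C8a in one event, four ring carbons coming from the diene and two from the alkyne. No stereocentre is created: the two bridgehead centres of 17 are erased on aromatisation and the ketal carbon is not stereogenic. Regiochemistry is the selectivity required and is secured by polarisation, since the diene CH terminus (pushed by both silyloxy groups) carries the largest HOMO coefficient and the ynone β-carbon C5 the largest LUMO coefficient, so the acyl-bearing C4a ends up between C8a–O and C5. Chemoselectivity rests on the ynone being the only strongly electron-poor two-carbon π system, and the one internal competitor, the pyrone acting as a diene toward its own tethered ynone, should be outpaced by using the far more nucleophilic 16 in excess and consuming the alkyne at 80 °C before the temperature is raised for the cycloreversion; buffered fluoride then removes both aryl silyl groups without touching the ketal.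

Step 8
Reactants: 19 1-[2,4-dihydroxy-6-(3-methylbutyl)phenyl]-2-(3-{[4-(benzyloxy)-2-oxo-2H-pyran-6-yl]methyl}-1,5-dihydro-3H-2,4-benzodioxepin-3-yl)ethan-1-one
Product: 21 racemic 2,7-dihydroxy-2-[(4-hydroxy-2-oxo-2H-pyran-6-yl)methyl]-5-(3-methylbutyl)-2,3-dihydro-4H-chromen-4-one, via open-chain 1,3-diketone 20 (not isolated)
Conditions: H2 (1 atm), 10% Pd/C, EtOAc, rt
Reagents that add atoms: none
Why: Catalytic hydrogenolysis of benzylic C–O bonds should remove the pyronyl benzyl ether and open the benzodioxepine ketal (the resulting hemiketal sheds 2-methylbenzyl alcohol), and the freed C2 ketone of 20 is captured by the C8a phenol in a 6-exo-trig hemiketalisation, no acid being present that could dehydrate the product to the chromone; C2 is formed without control at this stage.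

Step 9
Reactants: 21 racemic 2,7-dihydroxy-2-[(4-hydroxy-2-oxo-2H-pyran-6-yl)methyl]-5-(3-methylbutyl)-2,3-dihydro-4H-chromen-4-one; 22 N,N-dimethyl-1-phenylethylamine
Product: 23 N,N-dimethyl-1-phenylethylammonium salt of the (2R)-hemiketal (pyron-4-olate)
Conditions: 22 (1.0 equiv, used as whichever enantiomer deposits the (2R)-salt), iPrOAc–heptane, 35 °C then slow cooling to 5 °C, seeded slurry aged until the liquor is depleted
Reagents that add atoms: none
Why: Proposed new method: the hemiketal epimerises through ring–chain tautomerism (reversible opening to the achiral diketone 20, catalysed by the amine–pyronate pair), so selective crystallisation of the less soluble diastereomeric tertiary-ammonium pyronate should drain the whole sample into one C2 configuration, the lattice of the ammonium salt being the controlling element and the tertiary amine being unable to condense with the ketone; the closest known reaction types are the crystallisation-induced diastereomer transformation of configurationally labile acids as chiral-amine salts and the crystallisation of single anomers of mutarotating lactols.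

Step 10
Reactants: 23 N,N-dimethyl-1-phenylethylammonium salt of the (2R)-hemiketal (pyron-4-olate)
Product: 24 (2R)-2,7-dihydroxy-2-[(4-hydroxy-2-oxo-2H-pyran-6-yl)methyl]-5-(3-methylbutyl)-2,3-dihydro-4H-chromen-4-one
Conditions: aq. citric acid, EtOAc, 0 °C; evaporation below 20 °C
Reagents that add atoms: none
Why: Acid–base liberation of the free hydroxypyrone from its ammonium salt (salt break of a resolution) at 0 °C, where without base the ring–chain equilibration should be slow, so the (2R) configuration fixed in the crystal is retained.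

Compound list

1 | 4-hydroxy-6-methyl-2H-pyran-2-one | Cc1cc(O)cc(=O)o1 | starting material
2 | 4-(benzyloxy)-6-methyl-2H-pyran-2-one | Cc1cc(OCc2ccccc2)cc(=O)o1 | intermediate
3 | lithiated pyrone (lithium dienolate of 2, drawn C-lithiated) | [Li]Cc1cc(OCc2ccccc2)cc(=O)o1 | intermediate
4 | [4-(benzyloxy)-2-oxo-2H-pyran-6-yl]acetic acid | OC(=O)Cc1cc(OCc2ccccc2)cc(=O)o1 | intermediate
5 | Meldrum's acid (2,2-dimethyl-1,3-dioxane-4,6-dione) | CC1(C)OC(=O)CC(=O)O1 | starting material
6 | 5-{2-[4-(benzyloxy)-2-oxo-2H-pyran-6-yl]-1-hydroxyethylidene}-2,2-dimethyl-1,3-dioxane-4,6-dione (acyl Meldrum's acid) | CC1(C)OC(=O)C(=C(O)Cc2cc(OCc3ccccc3)cc(=O)o2)C(=O)O1 | intermediate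
7 | 4-[4-(benzyloxy)-2-oxo-2H-pyran-6-yl]but-1-ene-1,3-dione (acylketene) | O=C=CC(=O)Cc1cc(OCc2ccccc2)cc(=O)o1 | intermediate
8 | 4-[4-(benzyloxy)-2-oxo-2H-pyran-6-yl]-N-methoxy-N-methyl-3-oxobutanamide | CON(C)C(=O)CC(=O)Cc1cc(OCc2ccccc2)cc(=O)o1 | intermediate
9 | 2-(3-{[4-(benzyloxy)-2-oxo-2H-pyran-6-yl]methyl}-1,5-dihydro-3H-2,4-benzodioxepin-3-yl)-N-methoxy-N-methylacetamide | CON(C)C(=O)CC1(Cc2cc(OCc3ccccc3)cc(=O)o2)OCc2ccccc2CO1 | intermediate
10 | 5-methylhex-1-yne | CC(C)CCC#C | starting material
11 | lithium 5-methylhex-1-yn-1-ide | CC(C)CCC#C[Li] | intermediate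
12 | lithium alkoxide of the N-methoxy-N-methyl hemiaminal from 9 and 11 (tetrahedral adduct, racemic) | CON(C)C(O[Li])(C#CCCC(C)C)CC1(Cc2cc(OCc3ccccc3)cc(=O)o2)OCc2ccccc2CO1 | intermediate
13 | 1-(3-{[4-(benzyloxy)-2-oxo-2H-pyran-6-yl]methyl}-1,5-dihydro-3H-2,4-benzodioxepin-3-yl)-7-methyloct-3-yn-2-one (key-step precursor) | CC(C)CCC#CC(=O)CC1(Cc2cc(OCc3ccccc3)cc(=O)o2)OCc2ccccc2CO1 | intermediate
14 | dimedone (5,5-dimethylcyclohexane-1,3-dione) | CC1(C)CC(=O)CC(=O)C1 | starting material
15 | 5,5-dimethyl-3-(trimethylsilyloxy)cyclohex-2-en-1-one | CC1(C)CC(=O)C=C(O[Si](C)(C)C)C1 | intermediate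
16 | 5,5-dimethyl-1,3-bis(trimethylsilyloxy)cyclohexa-1,3-diene | CC1(C)CC(O[Si](C)(C)C)=CC(O[Si](C)(C)C)=C1 | intermediate
17 | bicyclo[2.2.2]octa-2,5-diene cycloadduct of 13 and 16 (racemic; bridgeheads C8a–OSiMe3 and C6–H, bridge CH2–CMe2) | C[Si](C)(C)OC12CC(C)(C)C(C(O[Si](C)(C)C)=C1)C(CCC(C)C)=C2C(=O)CC1(Cc2cc(OCc3ccccc3)cc(=O)o2)OCc2ccccc2CO1 | intermediate
18 | 2,4-bis(trimethylsilyl) ether of 19 | CC(C)CCc1cc(O[Si](C)(C)C)cc(O[Si](C)(C)C)c1C(=O)CC1(Cc2cc(OCc3ccccc3)cc(=O)o2)OCc2ccccc2CO1 | intermediate
19 | 1-[2,4-dihydroxy-6-(3-methylbutyl)phenyl]-2-(3-{[4-(benzyloxy)-2-oxo-2H-pyran-6-yl]methyl}-1,5-dihydro-3H-2,4-benzodioxepin-3-yl)ethan-1-one (key-step product) | CC(C)CCc1cc(O)cc(O)c1C(=O)CC1(Cc2cc(OCc3ccccc3)cc(=O)o2)OCc2ccccc2CO1 | intermediate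
20 | 1-[2,4-dihydroxy-6-(3-methylbutyl)phenyl]-4-(4-hydroxy-2-oxo-2H-pyran-6-yl)butane-1,3-dione | CC(C)CCc1cc(O)cc(O)c1C(=O)CC(=O)Cc1cc(O)cc(=O)o1 | intermediate
21 | racemic 2,7-dihydroxy-2-[(4-hydroxy-2-oxo-2H-pyran-6-yl)methyl]-5-(3-methylbutyl)-2,3-dihydro-4H-chromen-4-one | CC(C)CCc1cc(O)cc2c1C(=O)CC(O)(Cc1cc(O)cc(=O)o1)O2 | intermediate
22 | N,N-dimethyl-1-phenylethylamine (one enantiomer, drawn here and in 23 without its configuration) | CC(N(C)C)c1ccccc1 | starting material
23 | N,N-dimethyl-1-phenylethylammonium 6-{[(2R)-2,7-dihydroxy-5-(3-methylbutyl)-4-oxo-3,4-dihydro-2H-chromen-2-yl]methyl}-2-oxo-2H-pyran-4-olate | CC(C)CCc1cc(O)cc2c1C(=O)C[C@@](O)(Cc1cc([O-])cc(=O)o1)O2.CC([NH+](C)C)c1ccccc1 | intermediate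
24 | (2R)-2,7-dihydroxy-2-[(4-hydroxy-2-oxo-2H-pyran-6-yl)methyl]-5-(3-methylbutyl)-2,3-dihydro-4H-chromen-4-one | CC(C)CCc1cc(O)cc2c1C(=O)C[C@@](O)(Cc1cc(O)cc(=O)o1)O2 | target

Total step count: 10. Longest linear sequence: 9 steps (steps 1–5 and 7–10); step 6 is the side branch.

Steps most likely to fail

1. Step 9 (bears the label "Proposed new method:"). The salt may fail to crystallise selectively, or epimerisation may be slower than base-induced loss of water from the hemiketal, so the liquor is not funnelled into one diastereomer. The fallback uses known chemistry and sets out from 21. The racemate would be resolved by preparative chromatography on a polysaccharide chiral stationary phase (amylose tris(3,5-dimethylphenylcarbamate), neutral eluent, column and fractions kept cold), which should give 24 directly. The (2S)-enantiomer F1 collected alongside would be re-equilibrated to 21 with a trace of Et3N in EtOAc and recycled. The route is rejoined at 24.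

2. Step 7. The intermolecular cycloaddition of the β-branched internal ynone with the diene terminus next to the gem-dimethyl group may be slow. Intramolecular cycloaddition of the pyrone (as diene) onto the tethered ynone, or thermal reopening of the ketal, could then overtake it. The fallback sets out from 13, which would be heated at about 80 °C in toluene, without Lewis acid, with 1-methoxy-1,3-bis(trimethylsilyloxy)buta-1,3-diene F2 (from methyl acetoacetate by two successive O-silylations). Its unhindered CH2 terminus should bond to C5 and its ketene-acetal carbon to C4a. The resulting 1,4-cyclohexadiene cycloadduct F3 should aromatise by loss of methanol, not by cycloreversion, to the bis(silyl) ether 18. The route is rejoined at 18, which is desilylated to 19 as in step 7.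

3. Step 8. The pyrone ring may be hydrogenated before the cyclic ketal is fully cleaved, or the catalyst surface may promote loss of water from the hemiketal to the chromone. The fallback sets out from 19, which would be treated with PPTS in aqueous acetone at room temperature to hydrolyse the cyclic ketal without hydrogen. The liberated diketone should close on O1 to racemic 2-{[4-(benzyloxy)-2-oxo-2H-pyran-6-yl]methyl}-2,7-dihydroxy-5-(3-methylbutyl)-2,3-dihydro-4H-chromen-4-one F4. A brief hydrogenolysis (H2, Pd/C, EtOAc) of its single benzyl ether should then give 21, where the route is rejoined.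

Further compounds

F1 | step 9 | (2S)-2,7-dihydroxy-2-[(4-hydroxy-2-oxo-2H-pyran-6-yl)methyl]-5-(3-methylbutyl)-2,3-dihydro-4H-chromen-4-one | CC(C)CCc1cc(O)cc2c1C(=O)C[C@](O)(Cc1cc(O)cc(=O)o1)O2
F2 | step 7 | 1-methoxy-1,3-bis(trimethylsilyloxy)buta-1,3-diene | COC(O[Si](C)(C)C)=CC(=C)O[Si](C)(C)C
F3 | step 7 | racemic 1,4-cyclohexadiene cycloadduct of 13 and F2 (C8a bearing OMe and OSiMe3) | COC1(O[Si](C)(C)C)C=C(O[Si](C)(C)C)CC(CCC(C)C)=C1C(=O)CC1(Cc2cc(OCc3ccccc3)cc(=O)o2)OCc2ccccc2CO1
F4 | step 8 | racemic 2-{[4-(benzyloxy)-2-oxo-2H-pyran-6-yl]methyl}-2,7-dihydroxy-5-(3-methylbutyl)-2,3-dihydro-4H-chromen-4-one | CC(C)CCc1cc(O)cc2c1C(=O)CC(O)(Cc1cc(OCc3ccccc3)cc(=O)o1)O2
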